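Count the enzyme first. The same charge goes into each flask, at different temperatures.

common to all: starting material 16 mM; free enzyme 1.6 µM; time 10 min

| flask | temperature |
|---|---|
| south-west | −5 °C |
| west | 55 °C |
| south-east | 25 °C |

    free enzyme + target → free enzyme + over-reaction product (k1 = 7400 M⁻¹ s⁻¹, Ea1 = 33.0 kJ mol⁻¹)
    free enzyme → unfolded enzyme (k2 = 7.6 × 10⁻⁴ s⁻¹, Ea2 = 271 kJ mol⁻¹)
    starting material + free enzyme → target + free enzyme, rate k3*[starting material]*[free enzyme]/(1 + ([starting material]/Km3) + ([target]/Kp3)) (Km3 = 1.9 mM, Kp3 = 0.36 mM, k3 = 7.2 × 10⁶ M⁻¹ s⁻¹, Ea3 = 15.0 kJ mol⁻¹)
    (constants at 25 °C)

- the constants hold at 25 °C; other temperatures follow from the activation energies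

1. which flask leads in amount of target, in percent of the starting material charged ("all alike" within 1.5 percentage points) (south-west / west / south-east / all alike)
2. how much target is there at the end, in percent of the starting material charged: south-west
3. how much target is there at the end, in percent of the starting material charged: west
4. how much target is there at the end, in percent of the starting material charged: south-east

Starting material is the limiting reagent, and its ledger has these lines: still there, target, over-reaction product. Free enzyme decays by first order, so its concentration summed up to the end of the run is its charge times the fraction unfolded by then, divided by the unfolding constant; where hardly any unfolds, this comes to charge times time. This gives the quantity we carry, the enzyme budget, a pure number for each flask: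

budget = making constant × enzyme charged × fraction unfolded / unfolding constant

Rearranging the rate law shows what conversion costs. With c the charge of starting material and x the amount turned into target, the entries are:

first-order entry: ln(c/[starting material])
saturation entry: x/Km
target-brake entry: (c·ln(c/[starting material]) − x)/Kp

The books close when the entries equal the budget.

In west, unfolding runs at 16.6 s⁻¹, so its time scale is far shorter than the run and the fraction unfolded counts as whole; the making constant is 1.25 × 10⁷ M⁻¹ s⁻¹, so the budget is 1.20. The same sum for the over-reaction step gives target an exposure of 0.240%, so we leave that line out. For small x the entries reduce to a quadratic:

x/c + x/Km + x²/(2·c·Kp) = budget, so x = 1.65 mM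

Our reckoning therefore puts target in west at 10.3% of the charge.

Up to the end of the run the budget is 5550 in south-east. In south-west the unfolding time scale is far longer than the run, so charge times time gives 3510. Both lie far above 52.9, the scale of the charge set by c/Km + c/Kp. We expect the first line to empty in those flasks, but the budget does not say how much target then survives.

The forecast names south-west as the leader, with 20.4% (19% to 22%) there, 10.1% (9% to 11.5%) in west and 0.34% (0.28% to 0.42%) in south-east. Its ground for the cold flasks is that “the target is then eaten by the enzyme”, far less at the lower temperature. Its west figure lies slightly below ours.

The simulation gives south-west as the leader, with 20.4% of target there, 10.1% in west and 0.342% in south-east.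

In west, 10.1% of target puts the entries at 1.20 against the budget of 1.20, with free enzyme at 0%. In south-west the main reason target stands at 20.4% is the over-reaction step: the run without that step holds 100% as target. The neighbour of south-east run at 40 °C, where free enzyme ends at 0%, has a budget of 108. With 3.8% of starting material left, its entries come to 114 if everything converted is counted as target, while 11.3% went on to over-reaction product and 84.9% stands as target.

The numbers are assumed; the run is a simulation.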